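**Plan**

1. Numbering used throughout: ring carbons C1–C10, with C1=C10 the (Z)-alkene (methyl on C10), C3 the propanoate carbon, C4=C5 the (E)-alkene (methyl on C4), C6 the lactone O–CH and C7 the ring carbon of the butenolide C=C; C11, C12 and C13 are the butenolide α-carbon, carbonyl and CH2OAc.
2. Retrosynthetic cuts, in order: the C3 ester; the butenolide at C7=C11 and O6–C12 (acetate Michael addition/intramolecular HWE on an α-ketol 2-phosphonoacrylate); then the ring bond C8–C9 of the ten-membered C7 ketone.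
3. Enabling feature: C8–C9 is both α to the C7 carbonyl and allylic to the C1=C10 alkene, so the carbocycle is the CO2-extrusion product of a twelve-membered allyl β-keto lactone (ring O on C9, ring C=O on C8), which Pd(0) contracts to the ten-membered ring.
4. Forward order: (R)-solketal → (E)-enal (C3–C7) → allylboration (C1, C2) → methacrylate RCM lactone (C9, C10) → reduction, bromoacetate, SmI2 macro-Reformatsky (12-ring) → oxidation → ring contraction (10-ring) → butenolide → propanoate.
5. Stereochemistry: C6 from the chiral pool, C3 from reagent-controlled allylboration, 4E from the stabilised Wittig ylide, 1(10)Z from the six-membered lactone; the key step creates no stereocentre.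

Key step: step 13

Assumption: the configuration is taken exactly as drawn, i.e. 3S,6R with 1(10)Z and 4E in the numbering above; all reagents named are taken as commercial.

**Route**

Step 1
Reactants: 1 (R)-solketal, [(4R)-2,2-dimethyl-1,3-dioxolan-4-yl]methanol
Product: 3 (2E)-3-[(4R)-2,2-dimethyl-1,3-dioxolan-4-yl]-2-methylprop-2-enal, via (S)-glyceraldehyde acetonide 2 (not isolated)
Conditions: TEMPO (10 mol %), PhI(OAc)2, CH2Cl2, rt; then Ph3P=C(Me)CHO, 40 °C
Reagents that add atoms: 2-(triphenylphosphoranylidene)propanal, CC(C=O)=P(c1ccccc1)(c1ccccc1)c1ccccc1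
Why: TEMPO/PhI(OAc)2 oxidises the primary alcohol under non-basic conditions that leave the acetonide and the α-stereocentre of 2 intact, and the stabilised α-methyl formyl ylide should then give the (E)-trisubstituted enal in a one-pot oxidation–Wittig olefination; the dioxolane stereocentre (later C6) comes from the chiral pool.

Step 2
Reactants: 3 (2E)-3-[(4R)-2,2-dimethyl-1,3-dioxolan-4-yl]-2-methylprop-2-enal
Product: 4 (1E,3S)-1-[(4R)-2,2-dimethyl-1,3-dioxolan-4-yl]-2-methylhexa-1,5-dien-3-ol
Conditions: (−)-Ipc2B(allyl) (from (+)-α-pinene), Et2O, −78 °C; then NaOH, H2O2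
Reagents that add atoms: (−)-B-allyldiisopinocampheylborane, C=CCB([C@@H]1C[C@@H]2C[C@@H](C2(C)C)[C@H]1C)[C@@H]1C[C@@H]2C[C@@H](C2(C)C)[C@H]1C
Why: Brown asymmetric allylboration, in which the (+)-α-pinene-derived reagent should deliver allyl to the Si face of the enal through a chair-like six-membered transition state and so set the (S)-carbinol centre (later C3) under reagent control, the remote dioxolane centre having little influence.

Step 3
Reactants: 4 (1E,3S)-1-[(4R)-2,2-dimethyl-1,3-dioxolan-4-yl]-2-methylhexa-1,5-dien-3-ol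
Product: 5 (1E,3S)-1-[(4R)-2,2-dimethyl-1,3-dioxolan-4-yl]-2-methylhexa-1,5-dien-3-yl 2-methylprop-2-enoate
Conditions: methacryloyl chloride, Et3N, DMAP (cat.), CH2Cl2, 0 °C
Reagents that add atoms: methacryloyl chloride, CC(=C)C(=O)Cl
Why: DMAP-catalysed acylation of the secondary allylic alcohol installs the alkene partner for ring closure without touching a stereocentre.

Step 4
Reactants: 5 (1E,3S)-1-[(4R)-2,2-dimethyl-1,3-dioxolan-4-yl]-2-methylhexa-1,5-dien-3-yl 2-methylprop-2-enoate
Product: 6 (6S)-6-{(1E)-1-[(4R)-2,2-dimethyl-1,3-dioxolan-4-yl]prop-1-en-2-yl}-3-methyl-5,6-dihydro-2H-pyran-2-one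
Conditions: Grubbs second-generation catalyst (5 mol %), CH2Cl2 (5 mM), 40 °C
Reagents that add atoms: none
Why: Ring-closing metathesis between the terminal vinyl group and the methacrylate alkene gives the six-membered unsaturated lactone, in which the new trisubstituted alkene can only be cis within the ring, so the (Z)-geometry of the later C1=C10 bond is fixed here; the hindered C4=C5 alkene should not take part.

Step 5
Reactants: 6 (6S)-6-{(1E)-1-[(4R)-2,2-dimethyl-1,3-dioxolan-4-yl]prop-1-en-2-yl}-3-methyl-5,6-dihydro-2H-pyran-2-one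
Product: 7 (6S)-6-[(2E,4R)-4,5-dihydroxypent-2-en-2-yl]-3-methyl-5,6-dihydro-2H-pyran-2-one
Conditions: AcOH/H2O 4:1, 40 °C
Reagents that add atoms: none
Why: Acid-catalysed hydrolysis of the terminal acetonide, which the unsaturated lactone and the allylic C–O bonds should tolerate under these mild aqueous conditions.

Step 6
Reactants: 7 (6S)-6-[(2E,4R)-4,5-dihydroxypent-2-en-2-yl]-3-methyl-5,6-dihydro-2H-pyran-2-one
Product: 8 (6S)-6-[(2E,4R)-4,5-bis(triethylsilyloxy)pent-2-en-2-yl]-3-methyl-5,6-dihydro-2H-pyran-2-one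
Conditions: TESCl, imidazole, CH2Cl2, 0 °C
Reagents that add atoms: chlorotriethylsilane, CC[Si](Cl)(CC)CC
Why: Standard silylation of both hydroxyls as TES ethers, chosen because a primary TES ether can later be oxidised directly and a secondary TES ether can be removed beside a TBS ether.

Step 7
Reactants: 8 (6S)-6-[(2E,4R)-4,5-bis(triethylsilyloxy)pent-2-en-2-yl]-3-methyl-5,6-dihydro-2H-pyran-2-one
Product: 9 (2Z,5S,6E,8R)-2,6-dimethyl-8,9-bis(triethylsilyloxy)nona-2,6-diene-1,5-diol
Conditions: DIBAL-H (4 equiv), CH2Cl2, −78 → 0 °C; Rochelle salt work-up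
Reagents that add atoms: none
Why: DIBAL-H reduces the α,β-unsaturated lactone by 1,2-addition to the (Z)-allylic diol with retention of the ring-derived alkene geometry, silyl ethers being inert.

Step 8
Reactants: 9 (2Z,5S,6E,8R)-2,6-dimethyl-8,9-bis(triethylsilyloxy)nona-2,6-diene-1,5-diol
Product: 10 (2Z,5S,6E,8R)-5-hydroxy-2,6-dimethyl-8,9-bis(triethylsilyloxy)nona-2,6-dien-1-yl 2-bromoacetate
Conditions: BrCH2COBr (1.05 equiv), 2,4,6-collidine, CH2Cl2, −78 °C
Reagents that add atoms: bromoacetyl bromide, BrCC(=O)Br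
Why: Kinetically selective acylation of the unhindered primary allylic alcohol over the hindered secondary one at low temperature with a hindered pyridine base installs the future C8 and lactone carbonyl as the Reformatsky donor.

Step 9
Reactants: 10 (2Z,5S,6E,8R)-5-hydroxy-2,6-dimethyl-8,9-bis(triethylsilyloxy)nona-2,6-dien-1-yl 2-bromoacetate
Product: 11 (2Z,5S,6E,8R)-5-(tert-butyldimethylsilyloxy)-2,6-dimethyl-8,9-bis(triethylsilyloxy)nona-2,6-dien-1-yl 2-bromoacetate
Conditions: TBSOTf, 2,6-lutidine, CH2Cl2, −78 °C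
Reagents that add atoms: tert-butyldimethylsilyl trifluoromethanesulfonate, CC(C)(C)[Si](C)(C)OS(=O)(=O)C(F)(F)F
Why: Silylation of the remaining secondary allylic alcohol with the silyl triflate and a hindered base that cannot be alkylated by the bromoacetate; a silyl ether and not the final ester is used at C3 so that no second allylic ester is present in the palladium step.

Step 10
Reactants: 11 (2Z,5S,6E,8R)-5-(tert-butyldimethylsilyloxy)-2,6-dimethyl-8,9-bis(triethylsilyloxy)nona-2,6-dien-1-yl 2-bromoacetate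
Product: 12 (2Z,5S,6E,8R)-5-(tert-butyldimethylsilyloxy)-2,6-dimethyl-9-oxo-8-(triethylsilyloxy)nona-2,6-dien-1-yl 2-bromoacetate
Conditions: (COCl)2, DMSO, CH2Cl2, −78 → −35 °C; then i-Pr2NEt, −78 → −20 °C
Reagents that add atoms: none
Why: Under Swern conditions the chlorosulfonium ion cleaves the unhindered primary Si–O bond and the resulting alkoxysulfonium ion collapses to the aldehyde (direct Swern oxidation of primary TES ethers), leaving the secondary TES and TBS ethers in place; the cold hindered amine should spare the bromoacetate and the α-silyloxy stereocentre.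

Step 11
Reactants: 12 (2Z,5S,6E,8R)-5-(tert-butyldimethylsilyloxy)-2,6-dimethyl-9-oxo-8-(triethylsilyloxy)nona-2,6-dien-1-yl 2-bromoacetate
Product: 13 (5R,6E,8S,10Z)-8-(tert-butyldimethylsilyloxy)-4-hydroxy-7,11-dimethyl-5-(triethylsilyloxy)-1-oxacyclododeca-6,10-dien-2-one (both C4 epimers)
Conditions: SmI2 (3 equiv), THF, 0 °C, slow addition of 12 (final 2 mM)
Reagents that add atoms: none
Why: SmI2-mediated intramolecular Reformatsky reaction, in which the samarium(III) ester enolate is held to the aldehyde by chelation, an arrangement known to favour medium and large lactone rings at high dilution; the new carbinol centre forms as a mixture that is erased in the next step.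

Step 12
Reactants: 13 (5R,6E,8S,10Z)-8-(tert-butyldimethylsilyloxy)-4-hydroxy-7,11-dimethyl-5-(triethylsilyloxy)-1-oxacyclododeca-6,10-dien-2-one
Product: 14 (5R,6E,8S,10Z)-8-(tert-butyldimethylsilyloxy)-7,11-dimethyl-5-(triethylsilyloxy)-1-oxacyclododeca-6,10-diene-2,4-dione
Conditions: Dess–Martin periodinane, NaHCO3, CH2Cl2, 0 °C → rt
Reagents that add atoms: none
Why: Dess–Martin oxidation of the β-hydroxy lactone to the β-keto lactone under buffered conditions that should not epimerise the α-silyloxy ketone carbon C6.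

Step 13
Reactants: 14 (5R,6E,8S,10Z)-8-(tert-butyldimethylsilyloxy)-7,11-dimethyl-5-(triethylsilyloxy)-1-oxacyclododeca-6,10-diene-2,4-dione
Product: 16 (2R,3E,5S,7Z)-5-(tert-butyldimethylsilyloxy)-4,8-dimethyl-2-(triethylsilyloxy)cyclodeca-3,7-dien-1-one, via ring-contracted β-keto acid 15 (not isolated)
Conditions: Pd(PPh3)4 (10 mol %), THF (2 mM), 25 → 45 °C
Reagents that add atoms: none
Why: Proposed new method: Pd(0) ionises the lactone C9–O bond of 14 (the only allylic ester in the molecule, at a primary terminus) to an anti-configured π-allylpalladium cation tethered to a β-keto carboxylate, whose stabilised enolate carbon C8 attacks the CH2 terminus C9; the β-keto acid 15 so formed loses CO2, so the C(=O)–O unit is excised and the twelve-membered lactone becomes the ten-membered carbocycle. The closest known reaction type is the Tsuji/Saegusa decarboxylative allylation of acyclic allyl β-keto esters, supported by Pd-catalysed decarboxylative ring contractions of vinyl-substituted cyclic carbamates and by π-allylpalladium macrocyclisations of β-keto ester anions; new is that the allyl ester is a macrolactone, so that C–C bond formation is a ring contraction by two atoms. The carbocycle closes in a 10-endo sense with respect to the allyl unit (attack at C9, alkene kept in the ring), whereas the 8-exo alternative (attack at C1) would place the (E)-C4=C5 alkene in an eight-membered ring and is geometrically excluded. No stereocentre is created (C8 ends as CH2) and C3 and C6 are spectators, C6–H being spared because the nucleophile is the doubly stabilised β-keto carboxylate enolate and not a free ketone enolate. The step needs C- over O-allylation (soft stabilised enolate, and any O-allyl product can re-ionise), retention of the (Z)-alkene (syn–anti exchange would require η1-bonding at the secondary terminus C1 and should be slower than intramolecular capture) and suppression of oligomers (high dilution); the other two allylic oxygens are silyl ethers and cannot ionise.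

Step 14
Reactants: 16 (2R,3E,5S,7Z)-5-(tert-butyldimethylsilyloxy)-4,8-dimethyl-2-(triethylsilyloxy)cyclodeca-3,7-dien-1-one
Product: 17 (2R,3E,5S,7Z)-5-(tert-butyldimethylsilyloxy)-2-hydroxy-4,8-dimethylcyclodeca-3,7-dien-1-one
Conditions: PPTS (cat.), MeOH/CH2Cl2, 0 °C
Reagents that add atoms: none
Why: Acid-catalysed methanolysis removes the secondary TES ether selectively, because a TES ether is far more acid-labile than the TBS ether at C3.

Step 15
Reactants: 18 tert-butyl 2-(diethoxyphosphoryl)acetate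
Product: 20 tert-butyl 2-(diethoxyphosphoryl)prop-2-enoate, via hydroxymethyl adduct 19 (not isolated)
Conditions: (CH2O)n, piperidine (cat.), MeOH, reflux; then TsOH (cat.), toluene, reflux (Dean–Stark)
Reagents that add atoms: formaldehyde (as paraformaldehyde), C=O
Why: Base-catalysed hydroxymethylation of the phosphonoacetate with formaldehyde (Knoevenagel-type aldol) followed by acid-catalysed dehydration is the standard route to 2-phosphonoacrylates.

Step 16
Reactants: 20 tert-butyl 2-(diethoxyphosphoryl)prop-2-enoate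
Product: 21 2-(diethoxyphosphoryl)prop-2-enoic acid
Conditions: TFA, CH2Cl2, 0 °C → rt
Reagents that add atoms: none
Why: Acidolysis of the tert-butyl ester with loss of isobutene leaves the diethyl phosphonate and the acrylate untouched.

Step 17
Reactants: 17 (2R,3E,5S,7Z)-5-(tert-butyldimethylsilyloxy)-2-hydroxy-4,8-dimethylcyclodeca-3,7-dien-1-one; 21 2-(diethoxyphosphoryl)prop-2-enoic acid
Product: 22 (1R,2E,4S,6Z)-4-(tert-butyldimethylsilyloxy)-3,7-dimethyl-10-oxocyclodeca-2,6-dien-1-yl 2-(diethoxyphosphoryl)prop-2-enoate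
Conditions: DCC, DMAP (5 mol %), CH2Cl2, 0 °C
Reagents that add atoms: none
Why: Steglich esterification of the α-ketol hydroxyl with the carbodiimide-activated acid under near-neutral conditions, which should not epimerise C6.

Step 18
Reactants: 22 (1R,2E,4S,6Z)-4-(tert-butyldimethylsilyloxy)-3,7-dimethyl-10-oxocyclodeca-2,6-dien-1-yl 2-(diethoxyphosphoryl)prop-2-enoate
Product: 24 [(6Z,9S,10E,11aR)-9-(tert-butyldimethylsilyloxy)-6,10-dimethyl-2-oxo-2,4,5,8,9,11a-hexahydrocyclodeca[b]furan-3-yl]methyl acetate, via acetate Michael adduct 23 (not isolated)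
Conditions: CsOAc (3 equiv), 18-crown-6 (cat.), MeCN, rt
Reagents that add atoms: caesium acetate, CC(=O)[O-].[Cs+]
Why: Proposed new method: acetate should add reversibly in an oxa-Michael sense to the doubly activated 2-phosphonoacrylate, and the phosphonate carbanion of adduct 23 is then consumed irreversibly by intramolecular Horner–Wadsworth–Emmons olefination of the neighbouring ring ketone (5-exo addition, loss of diethyl phosphate), which closes the butenolide with its tetrasubstituted C7=C11 alkene and installs the acetoxymethyl group in the same operation; the closest known reaction type is the tandem Michael/Horner–Wadsworth–Emmons reaction of 2-phosphonoacrylates with alkoxide, thiolate and amine donors, here extended to a carboxylate donor; no stereocentre is formed, and the weakly basic acetate should leave C6 untouched.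

Step 19
Reactants: 24 [(6Z,9S,10E,11aR)-9-(tert-butyldimethylsilyloxy)-6,10-dimethyl-2-oxo-2,4,5,8,9,11a-hexahydrocyclodeca[b]furan-3-yl]methyl acetate
Product: 25 [(6Z,9S,10E,11aR)-9-hydroxy-6,10-dimethyl-2-oxo-2,4,5,8,9,11a-hexahydrocyclodeca[b]furan-3-yl]methyl acetate
Conditions: HF·pyridine, pyridine/THF, 0 °C → rt
Reagents that add atoms: none
Why: Fluoride-mediated cleavage of the secondary TBS ether under weakly acidic conditions that the butenolide and the allylic acetate tolerate.

Step 20
Reactants: 25 [(6Z,9S,10E,11aR)-9-hydroxy-6,10-dimethyl-2-oxo-2,4,5,8,9,11a-hexahydrocyclodeca[b]furan-3-yl]methyl acetate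
Product: 26 [(6Z,9S,10E,11aR)-6,10-dimethyl-2-oxo-9-(propanoyloxy)-2,4,5,8,9,11a-hexahydrocyclodeca[b]furan-3-yl]methyl acetate (target, CNP0238103.1)
Conditions: (EtCO)2O, Et3N, DMAP (cat.), CH2Cl2, 0 °C
Reagents that add atoms: propanoic anhydride, CCC(=O)OC(=O)CC
Why: DMAP-catalysed acylation of the secondary allylic alcohol with the anhydride gives the propanoate; the amine bases are too weak to deprotonate the butenolide γ-carbon C6.

**Compound list**

1 | (R)-solketal, [(4R)-2,2-dimethyl-1,3-dioxolan-4-yl]methanol | OC[C@@H]1COC(C)(C)O1 | starting material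
2 | (S)-glyceraldehyde acetonide, (4S)-2,2-dimethyl-1,3-dioxolane-4-carbaldehyde (not isolated) | O=C[C@@H]1COC(C)(C)O1 | intermediate
3 | (2E)-3-[(4R)-2,2-dimethyl-1,3-dioxolan-4-yl]-2-methylprop-2-enal | O=C/C(C)=C/[C@@H]1COC(C)(C)O1 | intermediate
4 | (1E,3S)-1-[(4R)-2,2-dimethyl-1,3-dioxolan-4-yl]-2-methylhexa-1,5-dien-3-ol | C=CC[C@H](O)/C(C)=C/[C@@H]1COC(C)(C)O1 | intermediate
5 | (1E,3S)-1-[(4R)-2,2-dimethyl-1,3-dioxolan-4-yl]-2-methylhexa-1,5-dien-3-yl 2-methylprop-2-enoate | C=CC[C@H](OC(=O)C(C)=C)/C(C)=C/[C@@H]1COC(C)(C)O1 | intermediate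
6 | (6S)-6-{(1E)-1-[(4R)-2,2-dimethyl-1,3-dioxolan-4-yl]prop-1-en-2-yl}-3-methyl-5,6-dihydro-2H-pyran-2-one | CC1=CC[C@@H](/C(C)=C/[C@@H]2COC(C)(C)O2)OC1=O | intermediate
7 | (6S)-6-[(2E,4R)-4,5-dihydroxypent-2-en-2-yl]-3-methyl-5,6-dihydro-2H-pyran-2-one | CC1=CC[C@@H](/C(C)=C/[C@@H](O)CO)OC1=O | intermediate
8 | (6S)-6-[(2E,4R)-4,5-bis(triethylsilyloxy)pent-2-en-2-yl]-3-methyl-5,6-dihydro-2H-pyran-2-one | CC1=CC[C@@H](/C(C)=C/[C@@H](O[Si](CC)(CC)CC)CO[Si](CC)(CC)CC)OC1=O | intermediate
9 | (2Z,5S,6E,8R)-2,6-dimethyl-8,9-bis(triethylsilyloxy)nona-2,6-diene-1,5-diol | OC/C(C)=C\C[C@H](O)/C(C)=C/[C@@H](O[Si](CC)(CC)CC)CO[Si](CC)(CC)CC | intermediate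
10 | (2Z,5S,6E,8R)-5-hydroxy-2,6-dimethyl-8,9-bis(triethylsilyloxy)nona-2,6-dien-1-yl 2-bromoacetate | BrCC(=O)OC/C(C)=C\C[C@H](O)/C(C)=C/[C@@H](O[Si](CC)(CC)CC)CO[Si](CC)(CC)CC | intermediate
11 | (2Z,5S,6E,8R)-5-(tert-butyldimethylsilyloxy)-2,6-dimethyl-8,9-bis(triethylsilyloxy)nona-2,6-dien-1-yl 2-bromoacetate | BrCC(=O)OC/C(C)=C\C[C@H](O[Si](C)(C)C(C)(C)C)/C(C)=C/[C@@H](O[Si](CC)(CC)CC)CO[Si](CC)(CC)CC | intermediate
12 | (2Z,5S,6E,8R)-5-(tert-butyldimethylsilyloxy)-2,6-dimethyl-9-oxo-8-(triethylsilyloxy)nona-2,6-dien-1-yl 2-bromoacetate | BrCC(=O)OC/C(C)=C\C[C@H](O[Si](C)(C)C(C)(C)C)/C(C)=C/[C@@H](O[Si](CC)(CC)CC)C=O | intermediate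
13 | (5R,6E,8S,10Z)-8-(tert-butyldimethylsilyloxy)-4-hydroxy-7,11-dimethyl-5-(triethylsilyloxy)-1-oxacyclododeca-6,10-dien-2-one (C4 epimers) | O=C1CC(O)[C@H](O[Si](CC)(CC)CC)/C=C(C)/[C@@H](O[Si](C)(C)C(C)(C)C)C/C=C(C)\CO1 | intermediate
14 | (5R,6E,8S,10Z)-8-(tert-butyldimethylsilyloxy)-7,11-dimethyl-5-(triethylsilyloxy)-1-oxacyclododeca-6,10-diene-2,4-dione | O=C1CC(=O)[C@H](O[Si](CC)(CC)CC)/C=C(C)/[C@@H](O[Si](C)(C)C(C)(C)C)C/C=C(C)\CO1 | intermediate
15 | (3R,4E,6S,8Z)-6-(tert-butyldimethylsilyloxy)-5,9-dimethyl-2-oxo-3-(triethylsilyloxy)cyclodeca-4,8-diene-1-carboxylic acid (not isolated) | O=C1C(C(=O)O)C/C(C)=C\C[C@H](O[Si](C)(C)C(C)(C)C)/C(C)=C/[C@H]1O[Si](CC)(CC)CC | intermediate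
16 | (2R,3E,5S,7Z)-5-(tert-butyldimethylsilyloxy)-4,8-dimethyl-2-(triethylsilyloxy)cyclodeca-3,7-dien-1-one | O=C1CC/C(C)=C\C[C@H](O[Si](C)(C)C(C)(C)C)/C(C)=C/[C@H]1O[Si](CC)(CC)CC | intermediate
17 | (2R,3E,5S,7Z)-5-(tert-butyldimethylsilyloxy)-2-hydroxy-4,8-dimethylcyclodeca-3,7-dien-1-one | O=C1CC/C(C)=C\C[C@H](O[Si](C)(C)C(C)(C)C)/C(C)=C/[C@H]1O | intermediate
18 | tert-butyl 2-(diethoxyphosphoryl)acetate | CCOP(=O)(OCC)CC(=O)OC(C)(C)C | starting material
19 | tert-butyl 2-(diethoxyphosphoryl)-3-hydroxypropanoate (not isolated) | CCOP(=O)(OCC)C(CO)C(=O)OC(C)(C)C | intermediate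
20 | tert-butyl 2-(diethoxyphosphoryl)prop-2-enoate | C=C(C(=O)OC(C)(C)C)P(=O)(OCC)OCC | intermediate
21 | 2-(diethoxyphosphoryl)prop-2-enoic acid | C=C(C(=O)O)P(=O)(OCC)OCC | intermediate
22 | (1R,2E,4S,6Z)-4-(tert-butyldimethylsilyloxy)-3,7-dimethyl-10-oxocyclodeca-2,6-dien-1-yl 2-(diethoxyphosphoryl)prop-2-enoate | O=C1CC/C(C)=C\C[C@H](O[Si](C)(C)C(C)(C)C)/C(C)=C/[C@H]1OC(=O)C(=C)P(=O)(OCC)OCC | intermediate
23 | (1R,2E,4S,6Z)-4-(tert-butyldimethylsilyloxy)-3,7-dimethyl-10-oxocyclodeca-2,6-dien-1-yl 3-acetoxy-2-(diethoxyphosphoryl)propanoate, formed as its α-carbanion (not isolated) | O=C1CC/C(C)=C\C[C@H](O[Si](C)(C)C(C)(C)C)/C(C)=C/[C@H]1OC(=O)C(COC(C)=O)P(=O)(OCC)OCC | intermediate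
24 | [(6Z,9S,10E,11aR)-9-(tert-butyldimethylsilyloxy)-6,10-dimethyl-2-oxo-2,4,5,8,9,11a-hexahydrocyclodeca[b]furan-3-yl]methyl acetate | CC(C)(C)[Si](C)(C)O[C@H]1C/C=C(/C)CCC2=C(COC(C)=O)C(=O)O[C@@H]2/C=C/1C | intermediate
25 | [(6Z,9S,10E,11aR)-9-hydroxy-6,10-dimethyl-2-oxo-2,4,5,8,9,11a-hexahydrocyclodeca[b]furan-3-yl]methyl acetate | O[C@H]1C/C=C(/C)CCC2=C(COC(C)=O)C(=O)O[C@@H]2/C=C/1C | intermediate
26 | [(6Z,9S,10E,11aR)-6,10-dimethyl-2-oxo-9-(propanoyloxy)-2,4,5,8,9,11a-hexahydrocyclodeca[b]furan-3-yl]methyl acetate | CCC(=O)O[C@H]1C/C=C(/C)CCC2=C(COC(C)=O)C(=O)O[C@@H]2/C=C/1C | target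

**Step count and risks**

Total step count: 20. Longest linear sequence: 18 steps (steps 1–14 and 17–20, from (R)-solketal); steps 15–16 prepare the phosphonoacrylic acid 21.

Steps most likely to fail:

1. Step 13 (Proposed new method). What may go wrong: β-hydride elimination or protonation of the π-allyl/enolate pair before the strained ring closes, erosion of the (Z)-geometry by syn–anti isomerisation of the π-allyl unit, or oligomerisation. The fallback uses known chemistry and closes the ring from an open chain instead of contracting it. It sets out from lactone 14, which would be opened by DMAP-catalysed transesterification with methanol (toluene, 90 °C) to methyl (4R,5E,7S,9Z)-7-(tert-butyldimethylsilyloxy)-11-hydroxy-6,10-dimethyl-3-oxo-4-(triethylsilyloxy)undeca-5,9-dienoate F1. Methyl chloroformate and pyridine would convert the allylic alcohol into the carbonate methyl (4R,5E,7S,9Z)-7-(tert-butyldimethylsilyloxy)-11-(methoxycarbonyloxy)-6,10-dimethyl-3-oxo-4-(triethylsilyloxy)undeca-5,9-dienoate F2. Tsuji–Trost macrocyclisation of the stabilised β-keto ester anion (Pd2(dba)3, dppe, THF, slow addition, 60 °C) would give methyl (3R,4E,6S,8Z)-6-(tert-butyldimethylsilyloxy)-5,9-dimethyl-2-oxo-3-(triethylsilyloxy)cyclodeca-4,8-diene-1-carboxylate F3, and Krapcho demethoxycarbonylation (LiCl, wet DMSO, 120 °C) would come back to the route at ketone 16.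

2. Step 18 (Proposed new method). What may go wrong: acetate may be too weak a Michael donor, so that the acrylate oligomerises, or the α-acyloxy ketone epimerises at C6 before the carbanion forms. The fallback sets out from ester 22 and uses the established alkoxide-triggered Michael/HWE reaction with a protected oxygen donor. Sodium 4-methoxybenzyl oxide (PMBOH, NaH, THF, −40 °C) would give (6Z,9S,10E,11aR)-9-(tert-butyldimethylsilyloxy)-3-[(4-methoxybenzyloxy)methyl]-6,10-dimethyl-4,5,8,9-tetrahydrocyclodeca[b]furan-2(11aH)-one F4. Oxidative debenzylation with DDQ (CH2Cl2, pH 7 buffer) would give (6Z,9S,10E,11aR)-9-(tert-butyldimethylsilyloxy)-3-(hydroxymethyl)-6,10-dimethyl-4,5,8,9-tetrahydrocyclodeca[b]furan-2(11aH)-one F5, and acetylation (Ac2O, pyridine) would come back to the route at 24.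

3. Step 11. What may go wrong: protonation of the samarium enolate (simple debromination), pinacol-type reduction of the aldehyde, or intermolecular aldol oligomerisation in competition with the twelve-membered ring closure. The fallback sets out from aldehyde 12 and replaces C–C ring closure by macrolactonisation. SnCl2-catalysed Roskamp homologation with tert-butyl diazoacetate would give tert-butyl (4R,5E,7S,9Z)-11-(2-bromoacetoxy)-7-(tert-butyldimethylsilyloxy)-6,10-dimethyl-3-oxo-4-(triethylsilyloxy)undeca-5,9-dienoate F6. Thiourea/NaHCO3 in EtOH would remove the bromoacetate to give tert-butyl (4R,5E,7S,9Z)-7-(tert-butyldimethylsilyloxy)-11-hydroxy-6,10-dimethyl-3-oxo-4-(triethylsilyloxy)undeca-5,9-dienoate F7. Thermolysis in refluxing toluene at high dilution would generate the acylketene, which the allylic hydroxyl traps (acylketene macrolactonisation), coming back to the route at β-keto lactone 14 and bypassing 13.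

**Further compounds**

F1 | step 13 | methyl (4R,5E,7S,9Z)-7-(tert-butyldimethylsilyloxy)-11-hydroxy-6,10-dimethyl-3-oxo-4-(triethylsilyloxy)undeca-5,9-dienoate | COC(=O)CC(=O)[C@H](O[Si](CC)(CC)CC)/C=C(C)/[C@@H](O[Si](C)(C)C(C)(C)C)C/C=C(C)\CO
F2 | step 13 | methyl (4R,5E,7S,9Z)-7-(tert-butyldimethylsilyloxy)-11-(methoxycarbonyloxy)-6,10-dimethyl-3-oxo-4-(triethylsilyloxy)undeca-5,9-dienoate | COC(=O)CC(=O)[C@H](O[Si](CC)(CC)CC)/C=C(C)/[C@@H](O[Si](C)(C)C(C)(C)C)C/C=C(C)\COC(=O)OC
F3 | step 13 | methyl (3R,4E,6S,8Z)-6-(tert-butyldimethylsilyloxy)-5,9-dimethyl-2-oxo-3-(triethylsilyloxy)cyclodeca-4,8-diene-1-carboxylate | O=C1C(C(=O)OC)C/C(C)=C\C[C@H](O[Si](C)(C)C(C)(C)C)/C(C)=C/[C@H]1O[Si](CC)(CC)CC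
F4 | step 18 | (6Z,9S,10E,11aR)-9-(tert-butyldimethylsilyloxy)-3-[(4-methoxybenzyloxy)methyl]-6,10-dimethyl-4,5,8,9-tetrahydrocyclodeca[b]furan-2(11aH)-one | CC(C)(C)[Si](C)(C)O[C@H]1C/C=C(/C)CCC2=C(COCc3ccc(OC)cc3)C(=O)O[C@@H]2/C=C/1C
F5 | step 18 | (6Z,9S,10E,11aR)-9-(tert-butyldimethylsilyloxy)-3-(hydroxymethyl)-6,10-dimethyl-4,5,8,9-tetrahydrocyclodeca[b]furan-2(11aH)-one | CC(C)(C)[Si](C)(C)O[C@H]1C/C=C(/C)CCC2=C(CO)C(=O)O[C@@H]2/C=C/1C
F6 | step 11 | tert-butyl (4R,5E,7S,9Z)-11-(2-bromoacetoxy)-7-(tert-butyldimethylsilyloxy)-6,10-dimethyl-3-oxo-4-(triethylsilyloxy)undeca-5,9-dienoate | CC(C)(C)OC(=O)CC(=O)[C@H](O[Si](CC)(CC)CC)/C=C(C)/[C@@H](O[Si](C)(C)C(C)(C)C)C/C=C(C)\COC(=O)CBr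
F7 | step 11 | tert-butyl (4R,5E,7S,9Z)-7-(tert-butyldimethylsilyloxy)-11-hydroxy-6,10-dimethyl-3-oxo-4-(triethylsilyloxy)undeca-5,9-dienoate | CC(C)(C)OC(=O)CC(=O)[C@H](O[Si](CC)(CC)CC)/C=C(C)/[C@@H](O[Si](C)(C)C(C)(C)C)C/C=C(C)\CO
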